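# Design of a synthesis of (2S)-5,7-dihydroxy-2-[4-methoxy-3,5-bis(3-methylbut-2-en-1-yl)phenyl]chroman-4-one (19)

## The problem

The target 19 is a (2S)-flavanone. Ring A is a phloroglucinol unit with free hydroxyls at C5 and C7, ring C is the dihydropyranone, and ring B at C2 is a 4-methoxyphenyl ring flanked at C3' and C5' by two 3-methylbut-2-enyl (prenyl) groups. Three pieces therefore meet around ring C, through O1–C2, the C2–C3–C4 arm and C4–C4a.

C2 is the only stereocenter, and nothing else in the molecule can relay asymmetry to it, so a catalyst or reagent has to set it. C2 is also fragile: once C4 is a ketone, C2 lies β to the carbonyl and carries O1 as a leaving group, so base opens ring C by retro-oxa-Michael reaction and erases the configuration. The ketone should therefore appear late, and the end-game should be acidic or neutral.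

The two trisubstituted prenyl alkenes exclude hydrogenation, strong Brønsted or Lewis acids and free electrophilic halogen. The C4' methyl ether must stay while O5 and O7 are set free, which rules out methyl or benzyl protection on ring A. Ring A itself is very electron-rich and is easily attacked by electrophiles.

The feature that opens the route is the substitution of C2. It bears ring B, O1 and C3, which is exactly the pattern of a branched 1-arylallyl aryl ether in which a vinyl group stands for C3–C4. In addition, a 3,5-dioxygenated phenyl ether has two equivalent ortho carbons, either of which can become C4a.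

## Retrosynthesis

**19 from 18.** The two acetal C–O bonds of the bis(methoxymethyl) ether 18 are the last to be broken. Methoxymethyl groups are preferred on O5 and O7 for three reasons: benzyl groups would need hydrogenolysis, which saturates the prenyl groups; methyl groups could not be removed beside the C4' methyl ether; silyl groups can be transferred to an aryloxide in the key step. Compound 18 differs from 19 only by these groups. The forward reaction must be an acid solvolysis mild enough to leave the prenyl alkenes and ring C alone.

**18 from 16.** Ring C is opened at C4–C4a, which leads to the (S)-3-aryl-3-aryloxypropanoic acid 16.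
- The neighbouring cut at O1–C2 would mean an oxa-Michael closure of an open enone, which is reversible and hard to make enantioselective.
- The C4–C4a cut leaves C2 as a plain benzylic aryl ether whose configuration can be fixed beforehand.
- The two ortho carbons of the ring A ether are equivalent, and each is activated by three oxygen substituents, so the acylation has only one possible outcome.
- The precursor has lost a ring and the sensitive β-aryloxy ketone.
- The forward reaction is an intramolecular Friedel–Crafts acylation that must spare the acetals, the prenyl alkenes and the benzylic C2–O1 bond.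

**16 from 12.** No skeletal bond is cut here. The acid 16 is traced through the aldehyde 15 and the primary alcohol 14 to the vinyl compound 12, so that the C3–C4 arm becomes a vinyl group. The gain is that 12 has no carbonyl group at all, so its stereocenter cannot be lost by elimination and re-addition. The forward steps must achieve two things:
- anti-Markovnikov hydration of the one monosubstituted alkene beside two trisubstituted ones;
- oxidation to the acid without chlorinating ring A or expelling the aryloxide.

**12 from 8 and 10.** The O1–C2 bond is cut. This is the strategic disconnection: it divides the molecule into two achiral fragments of similar size, the ring B cinnamyl methyl carbonate 8 and the symmetrical phenol 10, and it creates the only stereocenter in the step that joins them.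
- A cut at C2–ring B or C2–C3 would leave the stereocenter to be made by addition to a carbonyl group and bring the β-aryloxy carbonyl problem back.
- The forward reaction is an iridium-catalysed allylic etherification. It must be branched-selective, must occur on oxygen and not on carbon of the aryloxide, and must be face-selective.

**8 from 6.** The carbonate 8 comes from the allylic alcohol 7 by acylation, and 7 from the enoate 6 by 1,2-reduction. These are functional-group changes that fix the (E) geometry needed for a clean allyl complex.

**6 from 1.** The two aryl–CH2 bonds of the prenyl groups in 6 are cut to the dibromide 4 and the prenylstannane 5. The alkene of 4 is then cut to the aldehyde 2 and the phosphonate 3, and 2 comes from the commercial phenol 1 by O-methylation.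
- Cross-coupling at two defined C–Br bonds is preferred to direct C-prenylation of a phenoxide, which gives mixtures of O- and C-alkylated and of mono- and bis-alkylated products.
- The forward coupling must deliver the linear prenyl isomer at both positions.

**10 from 9.** The two acetal bonds of 10 are cut to phloroglucinol 9. The forward reaction is a statistical double etherification of a very cheap triol, accepted because it is a single step.

## Roads not taken

**Alternative 1:** The cut is C2–C3, made together with ring C. The diazomethyl ketone A1 carries the diazoacetyl group on ring A ortho to a benzyl ether of the ring B benzylic alcohol. A chiral dirhodium tetracarboxylate, Rh2(O2CR*)4 (divalent rhodium), would decompose it, and the carbenoid would insert into one of the two enantiotopic benzylic C–H bonds to give the bis-silyl flavanone A2.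
- Merits: ring C and the stereocenter arise in one step from an achiral precursor, the C–H bond is activated by both oxygen and an aryl group, and the route is shorter than the one adopted here. In step economy this road is clearly better.
- Weak points: a diazomethyl ketone gives an acceptor-only carbenoid, the class for which chiral dirhodium catalysts control the face least well. The insertion must form a six-membered ring while the ether oxygen sits at the five-ring distance, so oxonium ylide formation followed by a benzyl shift (Stevens rearrangement) to a five-membered ring isomer is a serious competitor. The two prenyl alkenes invite cyclopropanation, and ring B invites Buchner-type addition.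
- Comparison: the chosen plan is longer, but its stereo-defining step belongs to a reaction class with wide precedent for exactly this pairing of aryloxide and cinnamyl carbonate, and the prenyl groups are spectators in it.

**Alternative 2:** The cuts are C4a–C4, C4–C3 and O1–C2 at once. A palladium-catalysed carbonylative coupling (zerovalent palladium formed from PdCl2(PPh3)2) of the ortho-iodophenol A3 with the ring B arylacetylene A4, followed by cyclisation of the resulting ynone, would give the flavone A5.
- Merits: this is the most convergent road. Three bonds and ring C form in one operation, the iodide fixes the regiochemistry, no stereocenter is at risk during assembly, and A5 is reached in fewer steps than 18.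
- Weak points: A5 is flat, so C2 would have to be created afterwards by enantioselective 1,4-reduction of a 5-alkoxyflavone. Hydrogenation catalysts also reduce the prenyl alkenes and tend to over-reduce the ketone. Copper hydride reduction is slow on a β-aryl β-alkoxy enone, and the enolate formed can open ring C. A3 also requires a desymmetrising iodination or protection of phloroglucinol. The cyclisation can give five-ring products beside A5.
- Comparison: this road wins on convergence. The chosen plan counters by making the stereocenter with a dependable catalytic method while C2 is sp3 and carbonyl-free, and by never having to reduce anything beside the prenyl groups.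

**Alternative 3:** The cut is C3–C4. The lithio derivative of the dithiane A6 would open the (S)-aryl oxirane A7 at its CH2 terminus to give the (R)-hydroxy dithiane A8.
- Merits: the C–C bond formation is reliable, and the configuration of the carbinol is secure because no bond to the stereocenter is made. In this respect it equals the chosen plan.
- Weak points: the anion of A6 is flanked by two ortho acetal ethers and is hindered. A7 needs its own asymmetric step. Unmasking the dithiane requires soft electrophiles (mercury salts, halonium or hypervalent iodine reagents) that the prenyl alkenes and ring A tolerate poorly. After unmasking, the carbinol lies β to a ketone, and ring closure must proceed with inversion at a benzylic centre after selective removal of one of three acetal groups. Loss of water from this aldol-type intermediate is easy, and any closure after that is racemic.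
- Comparison: the road is longer and passes through the very β-oxygenated ketone that the chosen plan avoids until ring C is closed.

Key step: step 7

Assumption: the (Sa,Sc,Sc) enantiomer of the BINOL-derived N,N-bis(1-phenylethyl)phosphoramidite is taken to give the (S) ether 12, the sense usually drawn for this catalyst with cinnamyl carbonates and heteroatom nucleophiles. If a test run on 8 shows the opposite sense, the mirror-image ligand is used with nothing else changed.

## Route

Step 1
Reactants: 1 3,5-dibromo-4-hydroxybenzaldehyde
Product: 2 3,5-dibromo-4-methoxybenzaldehyde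
Conditions: MeI, K2CO3, DMF, rt
Reagents that add atoms: iodomethane (CI)
Why: Williamson O-methylation; the phenol between two bromine atoms is acidic and its phenoxide is alkylated cleanly by iodomethane while the aldehyde is untouched.

Step 2
Reactants: 2 3,5-dibromo-4-methoxybenzaldehyde; 3 triethyl phosphonoacetate
Product: 4 ethyl (E)-3-(3,5-dibromo-4-methoxyphenyl)prop-2-enoate
Conditions: LiCl, DBU, MeCN, rt
Reagents that add atoms: none
Why: Horner–Wadsworth–Emmons olefination with a stabilised phosphonate under mild LiCl/amine conditions; aryl aldehydes give the (E)-enoate, and the aryl bromides are inert.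

Step 3
Reactants: 4 ethyl (E)-3-(3,5-dibromo-4-methoxyphenyl)prop-2-enoate; 5 tributyl(3-methylbut-2-en-1-yl)stannane (2.5 equiv)
Product: 6 ethyl (E)-3-[4-methoxy-3,5-bis(3-methylbut-2-en-1-yl)phenyl]prop-2-enoate
Conditions: Pd(PPh3)4 (10 mol%), DMF, 100 °C
Reagents that add atoms: none
Why: Two-fold Stille coupling; zerovalent palladium inserts into each C–Br bond (activated by the para enoate), the allylic stannane transmetalates, and reductive elimination at the unsubstituted allyl terminus gives the linear prenyl groups. The ester and the enoate alkene, a poor Heck acceptor, are tolerated.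

Step 4
Reactants: 6 ethyl (E)-3-[4-methoxy-3,5-bis(3-methylbut-2-en-1-yl)phenyl]prop-2-enoate
Product: 7 (E)-3-[4-methoxy-3,5-bis(3-methylbut-2-en-1-yl)phenyl]prop-2-en-1-ol
Conditions: i-Bu2AlH (2.5 equiv), CH2Cl2, −78 °C; aq. potassium sodium tartrate
Reagents that add atoms: none
Why: 1,2-Reduction of an α,β-unsaturated ester to the allylic alcohol by i-Bu2AlH at low temperature; the isolated trisubstituted alkenes and the aryl ether do not react.

Step 5
Reactants: 7 (E)-3-[4-methoxy-3,5-bis(3-methylbut-2-en-1-yl)phenyl]prop-2-en-1-ol
Product: 8 (E)-3-[4-methoxy-3,5-bis(3-methylbut-2-en-1-yl)phenyl]prop-2-en-1-yl methyl carbonate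
Conditions: ClCO2Me, pyridine, CH2Cl2, 0 °C
Reagents that add atoms: methyl chloroformate (COC(=O)Cl)
Why: Acylation of the primary allylic alcohol with a chloroformate; the methyl carbonate is the leaving group that ionises on iridium with loss of carbon dioxide and methoxide.

Step 6
Reactants: 9 phloroglucinol (benzene-1,3,5-triol)
Product: 10 3,5-bis(methoxymethoxy)phenol
Conditions: MOMCl (2.0 equiv), i-Pr2NEt, DMF, 0 °C to rt
Reagents that add atoms: chloromethyl methyl ether (COCCl)
Why: O-Alkylation of the triol with two equivalents of the hard electrophile; the reaction is statistical and the bis-ether is separated from the mono- and tris-ethers by chromatography, which is acceptable in one step from a very cheap triol.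

Step 7
Reactants: 8 (E)-3-[4-methoxy-3,5-bis(3-methylbut-2-en-1-yl)phenyl]prop-2-en-1-yl methyl carbonate; 10 3,5-bis(methoxymethoxy)phenol (1.5 equiv)
Product: 12 (S)-1-[1-[3,5-bis(methoxymethoxy)phenoxy]prop-2-en-1-yl]-4-methoxy-3,5-bis(3-methylbut-2-en-1-yl)benzene (the branched 1-arylallyl aryl ether), via lithium 3,5-bis(methoxymethoxy)phenoxide 11 (not isolated)
Conditions: 10, n-BuLi (1.45 equiv), THF, 0 °C; then 8, [Ir(cod)Cl]2 (2 mol%), (Sa,Sc,Sc)-BINOL-derived N,N-bis(1-phenylethyl)phosphoramidite (4 mol%, preactivated with n-PrNH2), THF, 50 °C
Reagents that add atoms: none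
Why: The cyclometalated monovalent iridium phosphoramidite complex ionises carbonate 8 with loss of carbon dioxide and methoxide to an allyl complex of trivalent iridium, and aryloxide 11 attacks it from outside the coordination sphere, anti to the metal, at the aryl-bearing terminus. The closest known reaction type is the iridium–phosphoramidite allylic etherification of cinnamyl carbonates with lithium aryloxides, of which this is a direct application. No ring closes; the O1–C2 bond and the C2 stereocenter are formed. The stereocenter is controlled by the catalyst alone, since neither partner is chiral: the iridacycle exposes one face of the allyl unit, and the (Sa,Sc,Sc) ligand is taken to give (S). The step needs branched over linear attack, O- over C-allylation of the ambident aryloxide, and face selectivity. Branched attack is favoured by the iridium allyl complex itself, which directs nucleophiles to the substituted terminus, and ring B has no ortho substituent next to the allyl chain to disturb this. O-attack is favoured by the oxygen-centred lithium aryloxide in THF, and the electron-rich aryloxide is a poor leaving group, so the kinetic ether is not re-ionised. The prenyl alkenes carry no leaving group and do not take part.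

Step 8
Reactants: 12 (S)-1-[1-[3,5-bis(methoxymethoxy)phenoxy]prop-2-en-1-yl]-4-methoxy-3,5-bis(3-methylbut-2-en-1-yl)benzene
Product: 14 (S)-3-[3,5-bis(methoxymethoxy)phenoxy]-3-[4-methoxy-3,5-bis(3-methylbut-2-en-1-yl)phenyl]propan-1-ol, via B-alkyl-9-borabicyclo[3.3.1]nonane adduct 13 (not isolated)
Conditions: 9-BBN (1.3 equiv), THF, 0 °C to rt; then aq. NaOH, 30% H2O2, 0 °C
Reagents that add atoms: hydrogen peroxide (OO)
Why: Hydroboration–oxidation; 9-BBN adds to the monosubstituted alkene far faster than to the trisubstituted prenyl alkenes and places boron on the terminal carbon, and alkaline peroxide turns the C–B bond into C–OH. No bond to C2 is touched, so the configuration is kept.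

Step 9
Reactants: 14 (S)-3-[3,5-bis(methoxymethoxy)phenoxy]-3-[4-methoxy-3,5-bis(3-methylbut-2-en-1-yl)phenyl]propan-1-ol
Product: 15 (S)-3-[3,5-bis(methoxymethoxy)phenoxy]-3-[4-methoxy-3,5-bis(3-methylbut-2-en-1-yl)phenyl]propanal
Conditions: Dess–Martin periodinane, NaHCO3, CH2Cl2, 0 °C to rt
Reagents that add atoms: none
Why: Dess–Martin oxidation of a primary alcohol under buffered, essentially neutral conditions, which avoids base-induced β-elimination of the aryloxide; the aldehyde is carried on without chromatography.

Step 10
Reactants: 15 (S)-3-[3,5-bis(methoxymethoxy)phenoxy]-3-[4-methoxy-3,5-bis(3-methylbut-2-en-1-yl)phenyl]propanal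
Product: 16 (S)-3-[3,5-bis(methoxymethoxy)phenoxy]-3-[4-methoxy-3,5-bis(3-methylbut-2-en-1-yl)phenyl]propanoic acid
Conditions: NaClO2, NaH2PO4, 2-methyl-2-butene (large excess), t-BuOH/H2O, 0 °C to rt
Reagents that add atoms: sodium chlorite ([Na+].[O-]Cl=O)
Why: Pinnick oxidation at weakly acidic pH; the large excess of 2-methyl-2-butene takes up the hypochlorous acid so that the prenyl groups and ring A are spared, and the acetals survive the phosphate buffer.

Step 11
Reactants: 16 (S)-3-[3,5-bis(methoxymethoxy)phenoxy]-3-[4-methoxy-3,5-bis(3-methylbut-2-en-1-yl)phenyl]propanoic acid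
Product: 18 (2S)-2-[4-methoxy-3,5-bis(3-methylbut-2-en-1-yl)phenyl]-5,7-bis(methoxymethoxy)chroman-4-one, via mixed trifluoroacetic anhydride 17 (not isolated)
Conditions: (CF3CO)2O (1.5 equiv), CH2Cl2, 0 °C; quench into aq. NaHCO3
Reagents that add atoms: none
Why: Intramolecular Friedel–Crafts acylation through the acyl trifluoroacetate; the ring A carbon ortho to O1 is activated by two ortho and one para oxygen, the two ortho carbons are equivalent, and closure of the six-membered ring C needs no added strong acid. C2 is not involved, and its ionisation is disfavoured because the C4' methoxy group is twisted out of conjugation by its two ortho prenyl groups. Any acetal lost here is harmless because step 12 removes both.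

Step 12
Reactants: 18 (2S)-2-[4-methoxy-3,5-bis(3-methylbut-2-en-1-yl)phenyl]-5,7-bis(methoxymethoxy)chroman-4-one
Product: 19 (2S)-5,7-dihydroxy-2-[4-methoxy-3,5-bis(3-methylbut-2-en-1-yl)phenyl]chroman-4-one
Conditions: 3 M aq. HCl, MeOH, 50 °C
Reagents that add atoms: none
Why: Acid-catalysed acetal methanolysis; the 5-O-acetal, held by the C4 carbonyl, leaves first and the 7-O-acetal follows, while the aryl methyl ether and the prenyl alkenes tolerate dilute acid at moderate temperature. Acid is chosen over base because base would open ring C by retro-oxa-Michael reaction and racemise C2.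

## Compound list

1 | 3,5-dibromo-4-hydroxybenzaldehyde | O=Cc1cc(Br)c(O)c(Br)c1 | starting material
2 | 3,5-dibromo-4-methoxybenzaldehyde | COc1c(Br)cc(C=O)cc1Br | intermediate
3 | triethyl phosphonoacetate | CCOC(=O)CP(=O)(OCC)OCC | starting material
4 | ethyl (E)-3-(3,5-dibromo-4-methoxyphenyl)prop-2-enoate | CCOC(=O)/C=C/c1cc(Br)c(OC)c(Br)c1 | intermediate
5 | tributyl(3-methylbut-2-en-1-yl)stannane | CCCC[Sn](CCCC)(CCCC)CC=C(C)C | starting material
6 | ethyl (E)-3-[4-methoxy-3,5-bis(3-methylbut-2-en-1-yl)phenyl]prop-2-enoate | CCOC(=O)/C=C/c1cc(CC=C(C)C)c(OC)c(CC=C(C)C)c1 | intermediate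
7 | (E)-3-[4-methoxy-3,5-bis(3-methylbut-2-en-1-yl)phenyl]prop-2-en-1-ol | OC/C=C/c1cc(CC=C(C)C)c(OC)c(CC=C(C)C)c1 | intermediate
8 | (E)-3-[4-methoxy-3,5-bis(3-methylbut-2-en-1-yl)phenyl]prop-2-en-1-yl methyl carbonate | COC(=O)OC/C=C/c1cc(CC=C(C)C)c(OC)c(CC=C(C)C)c1 | intermediate
9 | phloroglucinol | Oc1cc(O)cc(O)c1 | starting material
10 | 3,5-bis(methoxymethoxy)phenol | COCOc1cc(O)cc(OCOC)c1 | intermediate
11 | lithium 3,5-bis(methoxymethoxy)phenoxide | [Li+].[O-]c1cc(OCOC)cc(OCOC)c1 | intermediate (not isolated)
12 | (S)-1-[1-[3,5-bis(methoxymethoxy)phenoxy]prop-2-en-1-yl]-4-methoxy-3,5-bis(3-methylbut-2-en-1-yl)benzene | C=C[C@@H](c1cc(CC=C(C)C)c(OC)c(CC=C(C)C)c1)Oc1cc(OCOC)cc(OCOC)c1 | intermediate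
13 | 9-[(S)-3-[3,5-bis(methoxymethoxy)phenoxy]-3-[4-methoxy-3,5-bis(3-methylbut-2-en-1-yl)phenyl]propyl]-9-borabicyclo[3.3.1]nonane | C(C[C@@H](c1cc(CC=C(C)C)c(OC)c(CC=C(C)C)c1)Oc1cc(OCOC)cc(OCOC)c1)B1C2CCCC1CCC2 | intermediate (not isolated)
14 | (S)-3-[3,5-bis(methoxymethoxy)phenoxy]-3-[4-methoxy-3,5-bis(3-methylbut-2-en-1-yl)phenyl]propan-1-ol | OCC[C@@H](c1cc(CC=C(C)C)c(OC)c(CC=C(C)C)c1)Oc1cc(OCOC)cc(OCOC)c1 | intermediate
15 | (S)-3-[3,5-bis(methoxymethoxy)phenoxy]-3-[4-methoxy-3,5-bis(3-methylbut-2-en-1-yl)phenyl]propanal | O=CC[C@@H](c1cc(CC=C(C)C)c(OC)c(CC=C(C)C)c1)Oc1cc(OCOC)cc(OCOC)c1 | intermediate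
16 | (S)-3-[3,5-bis(methoxymethoxy)phenoxy]-3-[4-methoxy-3,5-bis(3-methylbut-2-en-1-yl)phenyl]propanoic acid | OC(=O)C[C@@H](c1cc(CC=C(C)C)c(OC)c(CC=C(C)C)c1)Oc1cc(OCOC)cc(OCOC)c1 | intermediate
17 | (S)-3-[3,5-bis(methoxymethoxy)phenoxy]-3-[4-methoxy-3,5-bis(3-methylbut-2-en-1-yl)phenyl]propanoic trifluoroacetic anhydride | O=C(C[C@@H](c1cc(CC=C(C)C)c(OC)c(CC=C(C)C)c1)Oc1cc(OCOC)cc(OCOC)c1)OC(=O)C(F)(F)F | intermediate (not isolated)
18 | (2S)-2-[4-methoxy-3,5-bis(3-methylbut-2-en-1-yl)phenyl]-5,7-bis(methoxymethoxy)chroman-4-one | COCOc1cc(OCOC)c2C(=O)C[C@@H](c3cc(CC=C(C)C)c(OC)c(CC=C(C)C)c3)Oc2c1 | intermediate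
19 | (2S)-5,7-dihydroxy-2-[4-methoxy-3,5-bis(3-methylbut-2-en-1-yl)phenyl]chroman-4-one | COc1c(CC=C(C)C)cc([C@@H]2CC(=O)c3c(O)cc(O)cc3O2)cc1CC=C(C)C | target

## Step count and risks

Total step count: 12. Longest linear sequence: 11 steps (steps 1 to 5 and 7 to 12, from 1 to 19); step 6 is a one-step side branch that joins at step 7.

**Step 7 (key step).** Three things are most likely to go wrong:
- C-allylation: the aryloxide 11 is ambident and very electron-rich, so attack through a ring carbon could compete with attack through oxygen.
- Loss of branched and enantiomeric purity: the ether 12 could be re-ionised on iridium and drift toward the linear isomer, because its allyl unit carries an alkyl-rich aryl group.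
- The sense of induction could turn out opposite to the one assumed; this is cured by the mirror-image ligand.

Fallback for the first two: the O1–C2 bond is made by SN2 displacement instead. The path sets out from 7.
- Sharpless asymmetric epoxidation of 7 (Ti(Oi-Pr)4, L-(+)-diethyl tartrate, t-BuOOH, 4 Å sieves, CH2Cl2, −20 °C) touches only the allylic alcohol and gives [(2S,3S)-3-[4-methoxy-3,5-bis(3-methylbut-2-en-1-yl)phenyl]oxiran-2-yl]methanol F1.
- Hydride delivery to C2 of the epoxy alcohol with NaAlH2(OCH2CH2OMe)2 gives (R)-1-[4-methoxy-3,5-bis(3-methylbut-2-en-1-yl)phenyl]propane-1,3-diol F2.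
- Silylation of the primary hydroxyl (TBSCl, imidazole) gives (R)-3-(tert-butyldimethylsilyloxy)-1-[4-methoxy-3,5-bis(3-methylbut-2-en-1-yl)phenyl]propan-1-ol F3.
- Mitsunobu etherification with phenol 10 (PPh3, diisopropyl azodicarboxylate, toluene, 0 °C) inverts the carbinol and gives the (S)-silyl ether of 14, tert-butyl[(S)-3-[3,5-bis(methoxymethoxy)phenoxy]-3-[4-methoxy-3,5-bis(3-methylbut-2-en-1-yl)phenyl]propoxy]dimethylsilane F4.
- Fluoride (Bu4NF, THF) removes the silyl group, and the path comes back to the route at 14.

**Step 11.** The acylation liberates trifluoroacetic acid. Three processes could follow: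
- premature loss of the acetal groups, which is tolerable;
- intermolecular trifluoroacetylation of ring A by the anhydride;
- acid-promoted ionisation of the benzylic C2–O1 bond, which would erode the configuration or expel the phenol.

Fallback: a proton-free acylation that sets out from 16. The acid is converted with 1-chloro-N,N,2-trimethylprop-1-en-1-amine (CH2Cl2, 0 °C, no hydrogen chloride formed) into (S)-3-[3,5-bis(methoxymethoxy)phenoxy]-3-[4-methoxy-3,5-bis(3-methylbut-2-en-1-yl)phenyl]propanoyl chloride F5. Chloride is then abstracted with AgOTf in the presence of 2,6-di-tert-butyl-4-methylpyridine at −78 °C, so that the acyl triflate closes onto ring A while the base takes up the acid. The path comes back to the route at 18.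

**Step 10 (with step 9).** Two processes are the concern:
- hypochlorous acid formed from chlorite could chlorinate ring A or add to the prenyl alkenes if the scavenger does not outcompete them;
- aldehyde 15 could lose the aryloxide by β-elimination while being handled.

Fallback: a chlorine-free oxidation that sets out from 14 and does not isolate 15. Catalytic TEMPO with PhI(OAc)2 in MeCN–water takes the primary alcohol through the aldehyde hydrate directly to the acid, and the path comes back to the route at 16. It makes no new compound (F0).

**Step 3.** Two processes are the concern: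
- allyl transposition on palladium could deliver some 1,1-dimethylallyl (reverse prenyl) product;
- the second coupling, next to the methoxy group and the first prenyl group, could stall.

Fallback: the regiochemical question is removed by using a symmetrical allyl group and building the prenyl terminus afterwards. The path sets out from 4. Two-fold Stille coupling with allyltributylstannane (Pd(PPh3)4, DMF) gives ethyl (E)-3-(3,5-diallyl-4-methoxyphenyl)prop-2-enoate F6. Cross-metathesis with 2-methyl-2-butene as solvent and the second-generation Grubbs catalyst converts both allyl groups into prenyl groups; the conjugated enoate is far less reactive in metathesis. The path comes back to the route at 6.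

## Further compounds

F1 | step 7 | [(2S,3S)-3-[4-methoxy-3,5-bis(3-methylbut-2-en-1-yl)phenyl]oxiran-2-yl]methanol | OC[C@@H]1O[C@H]1c1cc(CC=C(C)C)c(OC)c(CC=C(C)C)c1
F2 | step 7 | (R)-1-[4-methoxy-3,5-bis(3-methylbut-2-en-1-yl)phenyl]propane-1,3-diol | OCC[C@@H](O)c1cc(CC=C(C)C)c(OC)c(CC=C(C)C)c1
F3 | step 7 | (R)-3-(tert-butyldimethylsilyloxy)-1-[4-methoxy-3,5-bis(3-methylbut-2-en-1-yl)phenyl]propan-1-ol | CC(C)(C)[Si](C)(C)OCC[C@@H](O)c1cc(CC=C(C)C)c(OC)c(CC=C(C)C)c1
F4 | step 7 | tert-butyl[(S)-3-[3,5-bis(methoxymethoxy)phenoxy]-3-[4-methoxy-3,5-bis(3-methylbut-2-en-1-yl)phenyl]propoxy]dimethylsilane | CC(C)(C)[Si](C)(C)OCC[C@@H](c1cc(CC=C(C)C)c(OC)c(CC=C(C)C)c1)Oc1cc(OCOC)cc(OCOC)c1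
F5 | step 11 | (S)-3-[3,5-bis(methoxymethoxy)phenoxy]-3-[4-methoxy-3,5-bis(3-methylbut-2-en-1-yl)phenyl]propanoyl chloride | ClC(=O)C[C@@H](c1cc(CC=C(C)C)c(OC)c(CC=C(C)C)c1)Oc1cc(OCOC)cc(OCOC)c1
F0 | step 10 | none | none
F6 | step 3 | ethyl (E)-3-(3,5-diallyl-4-methoxyphenyl)prop-2-enoate | CCOC(=O)/C=C/c1cc(CC=C)c(OC)c(CC=C)c1
A1 | alternative 1 | 1-[2-[[4-methoxy-3,5-bis(3-methylbut-2-en-1-yl)phenyl]methoxy]-4,6-bis(tert-butyldimethylsilyloxy)phenyl]-2-diazoethan-1-one | [N-]=[N+]=CC(=O)c1c(OCc2cc(CC=C(C)C)c(OC)c(CC=C(C)C)c2)cc(O[Si](C)(C)C(C)(C)C)cc1O[Si](C)(C)C(C)(C)C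
A2 | alternative 1 | (2S)-5,7-bis(tert-butyldimethylsilyloxy)-2-[4-methoxy-3,5-bis(3-methylbut-2-en-1-yl)phenyl]chroman-4-one | CC(C)(C)[Si](C)(C)Oc1cc(O[Si](C)(C)C(C)(C)C)c2C(=O)C[C@@H](c3cc(CC=C(C)C)c(OC)c(CC=C(C)C)c3)Oc2c1
A3 | alternative 2 | 2-iodo-3,5-bis(methoxymethoxy)phenol | COCOc1cc(O)c(I)c(OCOC)c1
A4 | alternative 2 | 5-ethynyl-2-methoxy-1,3-bis(3-methylbut-2-en-1-yl)benzene | C#Cc1cc(CC=C(C)C)c(OC)c(CC=C(C)C)c1
A5 | alternative 2 | 2-[4-methoxy-3,5-bis(3-methylbut-2-en-1-yl)phenyl]-5,7-bis(methoxymethoxy)chromen-4-one | COCOc1cc(OCOC)c2c(=O)cc(-c3cc(CC=C(C)C)c(OC)c(CC=C(C)C)c3)oc2c1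
A6 | alternative 3 | 2-[2,4,6-tris(methoxymethoxy)phenyl]-1,3-dithiane | COCOc1cc(OCOC)c(C2SCCCS2)c(OCOC)c1
A7 | alternative 3 | (S)-2-[4-methoxy-3,5-bis(3-methylbut-2-en-1-yl)phenyl]oxirane | C1O[C@H]1c1cc(CC=C(C)C)c(OC)c(CC=C(C)C)c1
A8 | alternative 3 | (R)-1-[4-methoxy-3,5-bis(3-methylbut-2-en-1-yl)phenyl]-2-[2-[2,4,6-tris(methoxymethoxy)phenyl]-1,3-dithian-2-yl]ethan-1-ol | COCOc1cc(OCOC)c(C2(C[C@@H](O)c3cc(CC=C(C)C)c(OC)c(CC=C(C)C)c3)SCCCS2)c(OCOC)c1
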